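**Strategy.** Ring B is disconnected at C9–C10 (labdane numbering). The key step copies the second half of labdane biosynthesis: protonation of the ring-A olefin of a 9,10-seco monocycle gives the C10 cation, the C8=C9 side-chain alkene captures it through a chair transition state (ring B, quaternary C10, trans fusion), and the same acid equilibrates the olefin isomers to the tetrasubstituted C8=C9 bond. The step exploits the fact that C8 and C9 of ring B are sp2 next to quaternary C10: the E/Z mixture and all double-bond regioisomers funnel into one product. The precursor is a cyclohexene ester carrying C4 and C5 (auxiliary-controlled Diels–Alder reaction, enolate methylation) and a bromoethyl-terminated side chain.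

Key step: step 9

Remark: atoms carry labdane numbers throughout; the C8=C9 geometry of 7, 12, 13 and 15 is drawn E, and the minor Z isomer expected from step 4 is carried on because step 9 erases this geometry.

Step 1
Reactants: 1 cyclopropyl methyl ketone; 2 vinylmagnesium bromide
Product: 3 2-cyclopropylbut-3-en-2-ol (racemic)
Conditions: THF, 0 °C to rt; aq. NH4Cl
Reagents that add atoms: none
Why: Grignard 1,2-addition to the ketone should give the tertiary cyclopropyl vinyl carbinol; its stereocentre forms racemic, which is harmless because step 2 destroys it.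

Step 2
Reactants: 3 2-cyclopropylbut-3-en-2-ol
Product: 4 (3E)-6-bromo-3-methylhexa-1,3-diene
Conditions: 48 % aq. HBr, 0 °C, short contact
Reagents that add atoms: hydrogen bromide, Br
Why: Julia cyclopropylcarbinyl-to-homoallyl rearrangement: the acid ionises the carbinol to a cation stabilised by the cyclopropane and the vinyl group, bromide opens the ring at CH2, and the E-diene is expected to predominate because the vinyl group, larger than methyl, turns away from the new chain (the Z-diene cannot reach the s-cis form and is lost in step 6).

Step 3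
Reactants: 4 (3E)-6-bromo-3-methylhexa-1,3-diene; 1 cyclopropyl methyl ketone
Product: 6 (5E)-2-cyclopropyl-6-methylocta-5,7-dien-2-ol (racemic), via Grignard reagent 5 (not isolated)
Conditions: Mg, THF, rt; then 1, 0 °C; aq. NH4Cl
Reagents that add atoms: none
Why: Grignard formation from the primary homoallylic bromide and 1,2-addition to the ketone should give the second cyclopropyl carbinol, again racemic at a centre that step 4 destroys.

Step 4
Reactants: 6 (5E)-2-cyclopropyl-6-methylocta-5,7-dien-2-ol
Product: 7 (3E,7E)-10-bromo-3,7-dimethyldeca-1,3,7-triene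
Conditions: 48 % aq. HBr, 0 °C, short contact
Reagents that add atoms: hydrogen bromide, Br
Why: A second Julia cyclopropylcarbinyl-to-homoallyl rearrangement, run under the conditions in which the same diene was already formed in step 2, should give mainly the 7E bromide; the 7Z isomer is not removed because this geometry is erased in step 9.

Step 5
Reactants: 8 (R)-4-benzyloxazolidin-2-one; 9 acryloyl chloride
Product: 11 (R)-3-acryloyl-4-benzyloxazolidin-2-one, via magnesium imide salt 10 (not isolated)
Conditions: MeMgBr, THF, 0 °C; then 9, −78 °C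
Reagents that add atoms: none
Why: N-Acylation of the magnesium salt of the oxazolidinone with the acid chloride at low temperature should give the acrylimide without conjugate addition; no stereocentre is formed.

Step 6
Reactants: 7 (3E,7E)-10-bromo-3,7-dimethyldeca-1,3,7-triene; 11 (R)-3-acryloyl-4-benzyloxazolidin-2-one
Product: 12 (R)-4-benzyl-3-{[(1S,2S)-2-[(3E)-6-bromo-3-methylhex-3-en-1-yl]-3-methylcyclohex-3-en-1-yl]carbonyl}oxazolidin-2-one
Conditions: Et2AlCl (1.4 equiv), CH2Cl2, −78 °C
Reagents that add atoms: none
Why: Diels–Alder reaction under aluminium chelate control: Et2AlCl locks the acrylimide s-cis between both carbonyl groups, the diene adds endo to the face opposite the benzyl group, and its 1-alkyl substituent directs the "ortho" orientation (C4 bonded to C5), which sets C5 and, cis to it, a temporary centre at C4.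

Step 7
Reactants: 12 the Diels–Alder imide
Product: 13 methyl (1S,2S)-2-[(3E)-6-bromo-3-methylhex-3-en-1-yl]-3-methylcyclohex-3-ene-1-carboxylate
Conditions: NaOMe (1.1 equiv), MeOH/CH2Cl2, 0 °C
Reagents that add atoms: sodium methoxide, [Na+].[O-]C
Why: Methoxide attacks the exocyclic imide carbonyl (transesterification by acyl substitution) and releases the auxiliary; any epimerisation at C4 is harmless since step 8 makes C4 planar.

Step 8
Reactants: 13 the methyl ester
Product: 15 methyl (1S,2R)-2-[(3E)-6-bromo-3-methylhex-3-en-1-yl]-1,3-dimethylcyclohex-3-ene-1-carboxylate, via lithium enolate 14 (not isolated)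
Conditions: LiN(iPr)2 (LDA, 1.1 equiv), THF, −78 °C; MeI, −78 to −20 °C
Reagents that add atoms: iodomethane, CI
Why: Ester enolate alkylation: allylic strain against the C10 methyl and the enolate holds the C5 side chain pseudoaxial, so iodomethane should add to the enolate face anti to it, which sets quaternary C4 with the ester cis to the side chain.

Step 9
Reactants: 15 methyl (1S,2R)-2-[(3E)-6-bromo-3-methylhex-3-en-1-yl]-1,3-dimethylcyclohex-3-ene-1-carboxylate
Product: 18 methyl (1S,4aS,8aR)-5-(2-bromoethyl)-1,4a,6-trimethyl-1,2,3,4,4a,7,8,8a-octahydronaphthalene-1-carboxylate, via exocyclic olefin isomer 16 (not isolated), via trisubstituted olefin isomer 17 (not isolated)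
Conditions: TfOH (0.5 equiv), CH2Cl2, −78 °C, then 0 °C
Reagents that add atoms: none
Why: TfOH protonates the ring-A olefin at C1 to give the tertiary C10 cation, C9 of the side-chain alkene attacks it to close ring B, and the tertiary C8 cation loses a proton; on warming, the same acid re-protonates the exocyclic and trisubstituted olefin isomers (16, 17) so that they drain through the common C8 cation into the tetrasubstituted C8=C9 olefin, the thermodynamic sink. The closest known reaction type is the acid-promoted cation–olefin cyclisation of monocyclic polyprenoids to trans-decalins (monocyclofarnesyl to drimane type) combined with acid-catalysed equilibration of the resulting olefins. Ring B closes in the 6-endo-trig mode through a chair-like transition state. C10 is controlled by C5: the C5–C6 bond stays equatorial on ring A and C9 bonds to the cation face on the side of H5, which pushes the C10 methyl axial and anti to H5 (trans fusion), while C8 and C9 end sp2 so that neither the E/Z ratio of the side-chain alkene nor the first site of proton loss matters. The step needs chemoselectivity (no third ring, no capture of C10 by the ester) and positional selectivity of the final olefin: the former is secured because the chain ends in an inert primary bromide instead of a π- or O-nucleophile and because ester participation at C10 is reversible with the non-nucleophilic triflate counterion, the latter by thermodynamic control.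

Step 10
Reactants: 18 the bicyclic bromide
Product: 19 methyl (1S,4aS,8aR)-5-(but-3-yn-1-yl)-1,4a,6-trimethyl-1,2,3,4,4a,7,8,8a-octahydronaphthalene-1-carboxylate
Conditions: LiC≡CH·H2NCH2CH2NH2, DMSO, rt
Reagents that add atoms: lithium acetylide–ethylenediamine complex, [Li+].[C-]#C.NCCN
Why: SN2 alkylation of lithium acetylide by the primary bromide adds C13 and C14; the ester has no α-hydrogen and is shielded at neopentyl C4, and no stereocentre is touched.

Step 11
Reactants: 19 the terminal alkyne
Product: 21 methyl (1S,4aS,8aR)-5-[(3E)-5-hydroxy-3-methylpent-3-en-1-yl]-1,4a,6-trimethyl-1,2,3,4,4a,7,8,8a-octahydronaphthalene-1-carboxylate, via alkenylalane 20 (not isolated)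
Conditions: Me3Al (2.5 equiv), Cp2ZrCl2 (0.5 equiv), CH2Cl2, 0 °C to rt; then n-BuLi, THF, −78 °C; (CH2O)n, −78 °C to rt
Reagents that add atoms: trimethylaluminium, C[Al](C)C; formaldehyde (as paraformaldehyde), C=O
Why: Negishi zirconium-catalysed carboalumination adds methyl (to C13) and aluminium (to C14) syn across the terminal alkyne, and the derived alanate adds to formaldehyde with retention, so the 13E trisubstituted olefin is set in one flask.

Step 12
Reactants: 21 the allylic alcohol
Product: 22 methyl (1S,4aS,8aR)-5-[(3E)-5-acetoxy-3-methylpent-3-en-1-yl]-1,4a,6-trimethyl-1,2,3,4,4a,7,8,8a-octahydronaphthalene-1-carboxylate (target)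
Conditions: Ac2O, pyridine, DMAP (cat.), CH2Cl2, rt
Reagents that add atoms: acetic anhydride, CC(=O)OC(C)=O
Why: DMAP-catalysed acetylation of the primary allylic alcohol (nucleophilic acyl substitution) should give the target without touching the stereocentres.

**Compound list**

1 | cyclopropyl methyl ketone (1-cyclopropylethan-1-one) | CC(=O)C1CC1 | starting material
2 | vinylmagnesium bromide | C=C[Mg]Br | starting material
3 | 2-cyclopropylbut-3-en-2-ol (racemic) | CC(O)(C=C)C1CC1 | intermediate
4 | (3E)-6-bromo-3-methylhexa-1,3-diene | C=C/C(C)=C/CCBr | intermediate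
5 | [(3E)-4-methylhexa-3,5-dien-1-yl]magnesium bromide (formed in the flask) | C=C/C(C)=C/CC[Mg]Br | intermediate
6 | (5E)-2-cyclopropyl-6-methylocta-5,7-dien-2-ol (racemic) | CC(O)(CC/C=C(C)/C=C)C1CC1 | intermediate
7 | (3E,7E)-10-bromo-3,7-dimethyldeca-1,3,7-triene | C=C/C(C)=C/CC/C(C)=C/CCBr | intermediate
8 | (R)-4-benzyloxazolidin-2-one | O=C1N[C@H](Cc2ccccc2)CO1 | starting material
9 | acryloyl chloride | C=CC(=O)Cl | starting material
10 | N-bromomagnesium salt of (R)-4-benzyloxazolidin-2-one (formed in the flask) | Br[Mg]N1[C@H](Cc2ccccc2)COC1=O | intermediate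
11 | (R)-3-acryloyl-4-benzyloxazolidin-2-one | C=CC(=O)N1[C@H](Cc2ccccc2)COC1=O | intermediate
12 | (R)-4-benzyl-3-{[(1S,2S)-2-[(3E)-6-bromo-3-methylhex-3-en-1-yl]-3-methylcyclohex-3-en-1-yl]carbonyl}oxazolidin-2-one | O=C([C@H]1CCC=C(C)[C@H]1CC/C(C)=C/CCBr)N1[C@H](Cc2ccccc2)COC1=O | intermediate
13 | methyl (1S,2S)-2-[(3E)-6-bromo-3-methylhex-3-en-1-yl]-3-methylcyclohex-3-ene-1-carboxylate | COC(=O)[C@H]1CCC=C(C)[C@H]1CC/C(C)=C/CCBr | intermediate
14 | lithium enolate of 13 (C4 planar, C5 unchanged; formed in the flask) | COC(O[Li])=C1CCC=C(C)[C@H]1CC/C(C)=C/CCBr | intermediate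
15 | methyl (1S,2R)-2-[(3E)-6-bromo-3-methylhex-3-en-1-yl]-1,3-dimethylcyclohex-3-ene-1-carboxylate | COC(=O)[C@@]1(C)CCC=C(C)[C@H]1CC/C(C)=C/CCBr | intermediate
16 | isomer of 18 with an exocyclic C8=CH2 bond instead of C8=C9 and H-9 α, trans to the C10 methyl (formed in the flask) | COC(=O)[C@@]1(C)CCC[C@]2(C)[C@@H](CCBr)C(=C)CC[C@@H]12 | intermediate
17 | isomer of 18 with a C7=C8 bond instead of C8=C9 and H-9 α (formed in the flask) | COC(=O)[C@@]1(C)CCC[C@]2(C)[C@@H](CCBr)C(C)=CC[C@@H]12 | intermediate
18 | methyl (1S,4aS,8aR)-5-(2-bromoethyl)-1,4a,6-trimethyl-1,2,3,4,4a,7,8,8a-octahydronaphthalene-1-carboxylate | COC(=O)[C@@]1(C)CCC[C@]2(C)C(CCBr)=C(C)CC[C@@H]12 | intermediate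
19 | methyl (1S,4aS,8aR)-5-(but-3-yn-1-yl)-1,4a,6-trimethyl-1,2,3,4,4a,7,8,8a-octahydronaphthalene-1-carboxylate | COC(=O)[C@@]1(C)CCC[C@]2(C)C(CCC#C)=C(C)CC[C@@H]12 | intermediate
20 | (E)-alkenyldimethylalane from 19 (C13 methyl, C14 AlMe2; formed in the flask) | COC(=O)[C@@]1(C)CCC[C@]2(C)C(CC/C(C)=C/[Al](C)C)=C(C)CC[C@@H]12 | intermediate
21 | methyl (1S,4aS,8aR)-5-[(3E)-5-hydroxy-3-methylpent-3-en-1-yl]-1,4a,6-trimethyl-1,2,3,4,4a,7,8,8a-octahydronaphthalene-1-carboxylate | COC(=O)[C@@]1(C)CCC[C@]2(C)C(CC/C(C)=C/CO)=C(C)CC[C@@H]12 | intermediate
22 | methyl (1S,4aS,8aR)-5-[(3E)-5-acetoxy-3-methylpent-3-en-1-yl]-1,4a,6-trimethyl-1,2,3,4,4a,7,8,8a-octahydronaphthalene-1-carboxylate (methyl 15-acetoxylabda-8,13E-dien-19-oate) | COC(=O)[C@@]1(C)CCC[C@]2(C)C(CC/C(C)=C/COC(C)=O)=C(C)CC[C@@H]12 | target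

**Step count.** Total: 12 steps. Longest linear sequence: 11 steps (steps 1–4 and 6–12, from cyclopropyl methyl ketone).

**Steps most likely to fail**

Step 9 (key step). Before ring closure the C10 cation may lose H5 and be re-protonated, which would erode the C5 configuration. Later, the equilibration may stall at the trisubstituted or exocyclic olefin, or trigger 1,2-shifts (hydride from C9, methyl from C10). The fallback separates ring closure from placement of the double bond. It sets out from 15, which is cyclised with SnCl4 in CH2Cl2 at −78 °C only. The unpurified mixture of 16, 17 and 18 is then subjected to Mukaiyama hydration (Co(acac)2, PhSiH3, O2, i-PrOH). This should convert 16 and 17 into the tertiary C8 alcohol F1, while the tetrasubstituted 18 is expected to react slowly and is carried through. Dehydration of F1 with PPh3/I2 in CH2Cl2 at rt, a reagent known to give the most substituted olefin from 8-hydroxy decalins of this type, comes back to the route at 18.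

Step 6. Facial control may erode (reaction through the non-chelated acrylimide or through the exo mode, which after step 8 appears as loss of enantiopurity), and the stoichiometric aluminium Lewis acid may oligomerise the triene. The fallback replaces auxiliary control by catalyst control. It sets out from 7, which is combined with commercial achiral 3-acryloyloxazolidin-2-one and 10 mol % [Cu((S,S)-tBu-box)](SbF6)2 (tBu-box = 2,2'-(propane-2,2-diyl)bis(4-tert-butyl-4,5-dihydrooxazole)) in CH2Cl2 at −20 °C. The square-planar copper chelate should expose the same acrylimide face as the (R)-benzyl auxiliary and give the achiral-imide cycloadduct F2. Methanolysis of F2 (NaOMe, MeOH, 0 °C) comes back to the route at 13.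

Step 10. The basic acetylide may remove an allylic C11 proton and eliminate HBr (E2) to a conjugated diene instead of substituting at C12. The fallback builds C13–C15 by an sp3–sp2 cross-coupling under non-basic conditions. It sets out from 18, which is converted with Zn dust and catalytic I2 in DMA at 70 °C into the alkylzinc bromide F3. Ethyl acetoacetate, Tf2O and aqueous Me4NOH should give the (E)-enol triflate F4. Negishi coupling of F3 with F4 (Pd(PPh3)4, THF/DMA, rt) should proceed with retention to the diester F5. i-Bu2AlH (2.1 equiv, CH2Cl2, −78 °C) should then reduce only the unhindered conjugated ethyl ester, the C19 ester being axial and neopentyl, and comes back to the route at 21.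

Further compounds
F1 | step 9 | methyl (1S,4aS,8aR)-5-(2-bromoethyl)-6-hydroxy-1,4a,6-trimethyldecahydronaphthalene-1-carboxylate (8α-OH, 9α-H drawn) | COC(=O)[C@@]1(C)CCC[C@]2(C)[C@@H](CCBr)[C@](C)(O)CC[C@@H]12
F2 | step 6 | 3-{[(1S,2S)-2-[(3E)-6-bromo-3-methylhex-3-en-1-yl]-3-methylcyclohex-3-en-1-yl]carbonyl}oxazolidin-2-one | O=C([C@H]1CCC=C(C)[C@H]1CC/C(C)=C/CCBr)N1CCOC1=O
F3 | step 10 | alkylzinc bromide from 18 (C12–ZnBr) | COC(=O)[C@@]1(C)CCC[C@]2(C)C(CC[Zn]Br)=C(C)CC[C@@H]12
F4 | step 10 | ethyl (2E)-3-{[(trifluoromethyl)sulfonyl]oxy}but-2-enoate | CCOC(=O)/C=C(C)/OS(=O)(=O)C(F)(F)F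
F5 | step 10 | 15-ethyl 19-methyl (13E)-labda-8,13-diene-15,19-dioate | COC(=O)[C@@]1(C)CCC[C@]2(C)C(CC/C(C)=C/C(=O)OCC)=C(C)CC[C@@H]12
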